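## Retrosynthetic overview
- The free acid comes from its tert-butyl ester. The cyclohexane (C6–C7 bond) and the γ-lactone (O6–C12 bond) are both closed in the last operation from a fully acyclic aldehyde/allylsilane. The carbocycle closes first and the lactone directly after it, and no ring exists before that point.
- The acyclic aldehyde comes from an acid made by an enantioselective boron Ireland–Claisen rearrangement of an itaconate allyl ester. This forms C5–C10, sets the vinyl/methyl quaternary centre, and brings in C3, C4, C5, C6 and C15 at the right oxidation level.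
- The allylic alcohol half comes from an asymmetric vinylogous Mukaiyama aldol reaction (C8–C9 bond, sets C8) between the prenal dienol ether and a 4-oxo-2-(silylmethyl)enoate. The angelate is put on while C8–OH is still acyclic and unhindered.
- Carbon sources: trimethyl phosphonoacetate, ICH2SiMe3, dimethoxyacetaldehyde, prenal, monomethyl itaconate and angelic acid.

C-labels below are elemane numbers: C6 is the lactone carbinol, C8 the angelate carbon, C10 the quaternary carbon and C15 the acid carbon.

Assumption: both antipodes of the chiral promoters of steps 5 and 10 are available. The antipode named is the one expected from the usual models and is exchanged if the sense proves opposite.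

## Route

Step 1
Reactants: 1 trimethyl phosphonoacetate; 2 (iodomethyl)trimethylsilane
Product: 3 methyl 2-(dimethoxyphosphoryl)-3-(trimethylsilyl)propanoate (racemic)
Conditions: NaH, THF–DMSO, 0 → 50 °C
Reagents that add atoms: none
Why: SN2 alkylation of the stabilised phosphonoacetate anion, in which the α-silyl iodide is a good SN2 partner, the bulky CH2SiMe3 group stops a second alkylation, and the new stereocentre is lost in step 2.

Step 2
Reactants: 3 methyl 2-(dimethoxyphosphoryl)-3-(trimethylsilyl)propanoate; 4 2,2-dimethoxyacetaldehyde (dried from the commercial aqueous solution)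
Product: 5 methyl (Z)-4,4-dimethoxy-2-[(trimethylsilyl)methyl]but-2-enoate (acetal carbon trans to CO2Me, cis to CH2SiMe3)
Conditions: NaH, THF, 0 °C → rt; chromatography
Reagents that add atoms: none
Why: Horner–Wadsworth–Emmons olefination, in which α-branched phosphonoacetates place the aldehyde residue trans to CO2Me and the minor isomer (which would later lactonise onto O8) is removed here.

Step 3
Reactants: 5 methyl (Z)-4,4-dimethoxy-2-[(trimethylsilyl)methyl]but-2-enoate
Product: 6 methyl (Z)-4-oxo-2-[(trimethylsilyl)methyl]but-2-enoate (CHO trans to CO2Me)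
Conditions: Amberlyst-15, acetone–H2O, rt
Reagents that add atoms: water, O
Why: Acid-catalysed acetal hydrolysis, which the ester-deactivated allylsilane survives without protodesilylation and which leaves the already more stable enal geometry untouched.

Step 4
Reactants: 7 3-methylbut-2-enal (prenal)
Product: 8 (E)-tert-butyldimethyl[(3-methylbuta-1,3-dien-1-yl)oxy]silane
Conditions: TBSOTf, Et3N, Et2O, 0 °C
Reagents that add atoms: tert-butyldimethylsilyl triflate, CC(C)(C)[Si](C)(C)OS(=O)(=O)C(F)(F)F
Why: Soft enolisation (O-silylation followed by γ-deprotonation) of the enal gives the extended E-dienol ether, the standard nucleophile for vinylogous Mukaiyama aldol reactions.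

Step 5
Reactants: 6 methyl (Z)-4-oxo-2-[(trimethylsilyl)methyl]but-2-enoate; 8 (E)-tert-butyldimethyl[(3-methylbuta-1,3-dien-1-yl)oxy]silane
Product: 10 methyl (2Z,4R,6E)-4,8-dihydroxy-6-methyl-2-[(trimethylsilyl)methyl]octa-2,6-dienoate, via hydroxy enal 9 (not isolated)
Conditions: B-phenyl oxazaborolidinone from N-Ts-L-tryptophan (50 mol %), iPrOH (1 equiv), EtCN, −78 °C; then MeOH, CeCl3·7H2O, NaBH4, −78 → −20 °C
Reagents that add atoms: none
Why: Asymmetric vinylogous Mukaiyama aldol reaction, in which the chiral boron Lewis acid shields one face of the very electrophilic aldehyde, γ-attack of the dienol ether makes C8–C9, sets C8 (R) and gives the E-enal, and a Luche reduction in the same flask reduces only the enal; O8 cannot lactonise because C8 is trans to CO2Me.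

Step 6
Reactants: 11 4-methyl hydrogen itaconate (4-methoxy-2-methylidene-4-oxobutanoic acid)
Product: 12 1-tert-butyl 4-methyl itaconate
Conditions: tert-butyl 2,2,2-trichloroacetimidate, cyclohexane–CH2Cl2, rt
Reagents that add atoms: tert-butyl 2,2,2-trichloroacetimidate, CC(C)(C)OC(=N)C(Cl)(Cl)Cl
Why: Imidate tert-butylation of the carboxylic acid, which the acid itself catalyses and which needs no base, so the itaconate does not slip into the mesaconate.

Step 7
Reactants: 12 1-tert-butyl 4-methyl itaconate
Product: 13 3-(tert-butoxycarbonyl)but-3-enoic acid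
Conditions: LiOH (1.05 equiv), THF–H2O, 0 °C; then HCl to pH 3
Reagents that add atoms: lithium hydroxide, [Li+].[OH-]
Why: Chemoselective saponification, in which the unhindered saturated methyl ester is cleaved far faster than the conjugated tert-butyl ester and the low temperature suppresses double-bond migration.

Step 8
Reactants: 10 methyl (2Z,4R,6E)-4,8-dihydroxy-6-methyl-2-[(trimethylsilyl)methyl]octa-2,6-dienoate; 13 3-(tert-butoxycarbonyl)but-3-enoic acid
Product: 14 1-tert-butyl 4-[(2E,5R,6Z)-5-hydroxy-7-(methoxycarbonyl)-3-methyl-8-(trimethylsilyl)octa-2,6-dien-1-yl] itaconate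
Conditions: DCC, DMAP (5 mol %), CH2Cl2, −20 °C
Reagents that add atoms: none
Why: Steglich esterification, in which the primary allylic OH is acylated well before the secondary C8–OH at low temperature and no stereocentre is touched.

Step 9
Reactants: 14 1-tert-butyl 4-[(2E,5R,6Z)-5-hydroxy-7-(methoxycarbonyl)-3-methyl-8-(trimethylsilyl)octa-2,6-dien-1-yl] itaconate; 15 angelic acid
Product: 17 the C8 angelate of 14 (5R; angelate Z), via angelic trichlorobenzoic anhydride 16 (not isolated)
Conditions: 15, 2,4,6-trichlorobenzoyl chloride, Et3N, toluene, rt; then 14, 60 °C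
Reagents that add atoms: none
Why: Yamaguchi-type mixed-anhydride acylation run without DMAP, the usual way to transfer an angeloyl group without Z → E (tiglate) isomerisation, with C8 keeping its configuration because only the O–H bond reacts.

Step 10
Reactants: 17 the C8 angelate of 14
Product: 19 (2R,3S,5R,6Z)-2-[1-(tert-butoxycarbonyl)ethenyl]-3-ethenyl-7-(methoxycarbonyl)-3-methyl-5-{[(2Z)-2-methylbut-2-enoyl]oxy}-8-(trimethylsilyl)oct-6-enoic acid, via boron ketene acetal 18 (not isolated)
Conditions: (R,R)-N,N'-(1,2-diphenylethane-1,2-diyl)bis[3,5-bis(trifluoromethyl)benzenesulfonamide], BBr3, CH2Cl2, rt, evaporate; 17, Et3N, toluene–hexane, −78 °C, then 4 °C, 48 h; aqueous work-up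
Reagents that add atoms: none
Why: Enantioselective boron Ireland–Claisen rearrangement, in which soft enolisation touches the only ester that has α-hydrogens, Et3N in toluene–hexane gives the E(O) ketene acetal (C4 cis to the allyl oxygen), this passes with the E-trisubstituted alkene through a chair that puts H5 anti to the C10 methyl (C5 R and C10 S), and the C2-symmetric diazaborolidine chooses the face independently of the remote C8 centre; allyl 3-substituted but-3-enoates of geraniol type are the closest known substrates.

Step 11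
Reactants: 19 the Ireland–Claisen acid
Product: 21 the aldehyde corresponding to 19 (CHO in place of CO2H, all configurations unchanged), via acid chloride 20 (not isolated)
Conditions: 1-chloro-N,N,2-trimethylprop-1-en-1-amine, CH2Cl2, 0 °C; then LiAlH(OtBu)3 (1.0 equiv), THF, −78 °C
Reagents that add atoms: none
Why: Neutral acid chloride formation followed by hindered-hydride reduction of the acid chloride, the most electrophilic carbonyl present, which stops at the aldehyde at −78 °C, leaves the four esters alone, and involves no base that could epimerise or conjugate C5.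

Step 12
Reactants: 21 the acyclic aldehyde
Product: 24 8β-angeloyloxyelema-1,3,11(13)-trien-6α,12-olid-15-oic acid (5R,6R,7R,8R,10S; CNP0256928.2), via silyl ether 22 (not isolated), via tert-butyl ester lactone 23 (not isolated)
Conditions: HNTf2 (5 mol %), CH2Cl2 (0.01 M), −78 → 0 °C; then TFA, 0 °C → rt
Reagents that add atoms: none
Why: Intramolecular Hosomi–Sakurai allylation followed by lactonisation, in which C7 of the ester-deactivated allylsilane attacks the silylium-activated aldehyde through a chair with the C5 acrylate, O6 and the C7 side chain all equatorial (attack anti to the C5 acrylate, Felkin sense) so that H5/H6/H7 come out trans/trans, Me3Si moves to O6, the silyl ether closes only on the neighbouring methyl ester (the tert-butyl ester does not react) to give the trans-fused α-methylene lactone, the metal-free donor avoids the 1,4-loss of angelate that an allyl zinc, indium or chromium species would suffer, and TFA finally frees the C15 acid.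

## Compound list
1 | trimethyl phosphonoacetate | COC(=O)CP(=O)(OC)OC | starting material
2 | (iodomethyl)trimethylsilane | C[Si](C)(C)CI | starting material
3 | methyl 2-(dimethoxyphosphoryl)-3-(trimethylsilyl)propanoate | COC(=O)C(C[Si](C)(C)C)P(=O)(OC)OC | intermediate
4 | 2,2-dimethoxyacetaldehyde | COC(OC)C=O | starting material
5 | methyl (Z)-4,4-dimethoxy-2-[(trimethylsilyl)methyl]but-2-enoate | COC(OC)/C=C(/C(=O)OC)C[Si](C)(C)C | intermediate
6 | methyl (Z)-4-oxo-2-[(trimethylsilyl)methyl]but-2-enoate | O=C/C=C(/C(=O)OC)C[Si](C)(C)C | intermediate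
7 | 3-methylbut-2-enal | CC(C)=CC=O | starting material
8 | (E)-tert-butyldimethyl[(3-methylbuta-1,3-dien-1-yl)oxy]silane | C=C(C)/C=C/O[Si](C)(C)C(C)(C)C | intermediate
9 | methyl (2Z,4R,6E)-4-hydroxy-6-methyl-8-oxo-2-[(trimethylsilyl)methyl]octa-2,6-dienoate | O=C/C=C(\C)C[C@@H](O)/C=C(/C(=O)OC)C[Si](C)(C)C | intermediate
10 | methyl (2Z,4R,6E)-4,8-dihydroxy-6-methyl-2-[(trimethylsilyl)methyl]octa-2,6-dienoate | OC/C=C(\C)C[C@@H](O)/C=C(/C(=O)OC)C[Si](C)(C)C | intermediate
11 | 4-methyl hydrogen itaconate | C=C(CC(=O)OC)C(=O)O | starting material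
12 | 1-tert-butyl 4-methyl itaconate | C=C(CC(=O)OC)C(=O)OC(C)(C)C | intermediate
13 | 3-(tert-butoxycarbonyl)but-3-enoic acid | C=C(CC(=O)O)C(=O)OC(C)(C)C | intermediate
14 | itaconate mono-ester of diol 10 (free C8–OH) | C=C(CC(=O)OC/C=C(\C)C[C@@H](O)/C=C(/C(=O)OC)C[Si](C)(C)C)C(=O)OC(C)(C)C | intermediate
15 | angelic acid | C/C=C(/C)C(=O)O | starting material
16 | angelic 2,4,6-trichlorobenzoic anhydride | C/C=C(/C)C(=O)OC(=O)c1c(Cl)cc(Cl)cc1Cl | intermediate
17 | C8 angelate of 14 | C=C(CC(=O)OC/C=C(\C)C[C@@H](OC(=O)/C(C)=C\C)/C=C(/C(=O)OC)C[Si](C)(C)C)C(=O)OC(C)(C)C | intermediate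
18 | E(O) boron ketene acetal of 17 | C=C(C(=O)OC(C)(C)C)/C=C(/OB1N(S(=O)(=O)c2cc(cc(c2)C(F)(F)F)C(F)(F)F)[C@H](c2ccccc2)[C@@H](c2ccccc2)N1S(=O)(=O)c1cc(cc(c1)C(F)(F)F)C(F)(F)F)OC/C=C(\C)C[C@@H](OC(=O)/C(C)=C\C)/C=C(/C(=O)OC)C[Si](C)(C)C | intermediate
19 | Ireland–Claisen acid (C5 R, C10 S, C8 R) | C=C[C@](C)(C[C@@H](OC(=O)/C(C)=C\C)/C=C(/C(=O)OC)C[Si](C)(C)C)[C@@H](C(=O)O)C(=C)C(=O)OC(C)(C)C | intermediate
20 | acid chloride of 19 | C=C[C@](C)(C[C@@H](OC(=O)/C(C)=C\C)/C=C(/C(=O)OC)C[Si](C)(C)C)[C@@H](C(=O)Cl)C(=C)C(=O)OC(C)(C)C | intermediate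
21 | acyclic aldehyde | C=C[C@](C)(C[C@@H](OC(=O)/C(C)=C\C)/C=C(/C(=O)OC)C[Si](C)(C)C)[C@@H](C=O)C(=C)C(=O)OC(C)(C)C | intermediate
22 | cyclohexane 6α-trimethylsilyl ether (methyl and tert-butyl esters intact) | C=C[C@]1(C)C[C@@H](OC(=O)/C(C)=C\C)[C@@H](C(=C)C(=O)OC)[C@H](O[Si](C)(C)C)[C@H]1C(=C)C(=O)OC(C)(C)C | intermediate
23 | tert-butyl ester of the target | C=C[C@]1(C)C[C@@H](OC(=O)/C(C)=C\C)[C@H]2C(=C)C(=O)O[C@@H]2[C@H]1C(=C)C(=O)OC(C)(C)C | intermediate
24 | CNP0256928.2 | C=C[C@]1(C)C[C@@H](OC(=O)/C(C)=C\C)[C@H]2C(=C)C(=O)O[C@@H]2[C@H]1C(=C)C(=O)O | target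

## Step count and risks
Total step count: 12.
Longest linear sequence: 9 (steps 1, 2, 3, 5, 8, 9, 10, 11, 12).

**Step 12 is the most likely to fail.** The required chair carries the C8 angelate axial and syn to the axial C10 methyl, so the flipped chair (wrong C6/C7 pair) or a slow reaction may win. The fallback sets out from 21 and comes back at 23, and it changes the order of ring formation. Heating 21 in toluene at about 120 °C lets its 1,5-diene undergo a Cope rearrangement, through a chair with CHO and the C9 chain equatorial and driven by conjugation, to the linear E,E-enal F1. The same silylium catalysis at high dilution then closes the ten-membered ring and the lactone together to give the germacranolide tert-butyl ester F2. In that closure C7 can be attacked anti to C9 with H8 inside, which is the sense that gives the natural C7/C8 relation, and there is no 1,3-diaxial clash. Thermolysis of F2 (xylene, about 160–200 °C) runs the Cope rearrangement back through the crown conformer and relays C6/C7 to C5/C10, giving 23. TFA then cleaves 23 as in step 12.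

**Step 10 is second.** It uses a stoichiometric chiral boron reagent on a substrate with five carbonyl groups. The fallback sets out from 10 and comes back at 21, and it moves the [3,3] step to a catalytic Claisen variant with a different oxygen carbon.
- Rh2(OAc)4-catalysed O–H insertion of tert-butyl diazo(dimethoxyphosphoryl)acetate into the primary OH gives the phosphonate ether F3.
- Acylation as in step 9 gives its angelate F4.
- Horner–Wadsworth–Emmons reaction with 4 (LiCl, DBU) gives the 2-(tert-butoxycarbonyl) allyl vinyl ether F5, and the isomer with C6 trans to the ether oxygen is separated.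
- A catalytic asymmetric Gosteli–Claisen rearrangement with Cu(SbF6)2·(S,S)-tBu-box (10 mol %) passes through the chair with C6 and C9 equatorial and gives the α-keto ester F6, which has the same C5/C10 pair.
- Ph3P=CH2 turns the ketone into the acrylate acetal F7.
- Amberlyst-15 in wet acetone unmasks 21.

**Step 5 is third.** The enantioselectivity of the vinylogous aldol reaction on this unusual enal is uncertain. The fallback sets out from 6 and 8 and comes back at 14, and it sets C8 by reduction instead of by C–C bond formation. The aldol reaction is run with BF3·OEt2 at −78 °C and followed by the same Luche reduction to give the racemic diol F8. Esterification as in step 8 gives the racemic mono-ester F9. Dess–Martin periodinane oxidises the secondary allylic alcohol to the enone F10. CBS reduction (Me-CBS oxazaborolidine, catecholborane, −78 °C) then delivers 14 under reagent control.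

## Further compounds
F1 | step 12 | linear E,E-enal (Cope isomer of 21) | O=C/C=C(/CC/C=C(\C)C[C@@H](OC(=O)/C(C)=C\C)/C=C(/C(=O)OC)C[Si](C)(C)C)C(=O)OC(C)(C)C
F2 | step 12 | germacranolide tert-butyl ester | C/C1=C\CC/C(C(=O)OC(C)(C)C)=C/[C@H]2OC(=O)C(=C)[C@@H]2[C@H](OC(=O)/C(C)=C\C)C1
F3 | step 10 | phosphonate ether of diol 10 | COP(=O)(OC)C(OC/C=C(\C)C[C@@H](O)/C=C(/C(=O)OC)C[Si](C)(C)C)C(=O)OC(C)(C)C
F4 | step 10 | angelate of F3 | COP(=O)(OC)C(OC/C=C(\C)C[C@@H](OC(=O)/C(C)=C\C)/C=C(/C(=O)OC)C[Si](C)(C)C)C(=O)OC(C)(C)C
F5 | step 10 | 2-(tert-butoxycarbonyl) allyl vinyl ether | COC(OC)/C=C(/OC/C=C(\C)C[C@@H](OC(=O)/C(C)=C\C)/C=C(/C(=O)OC)C[Si](C)(C)C)C(=O)OC(C)(C)C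
F6 | step 10 | α-keto ester acetal | C=C[C@](C)(C[C@@H](OC(=O)/C(C)=C\C)/C=C(/C(=O)OC)C[Si](C)(C)C)[C@@H](C(OC)OC)C(=O)C(=O)OC(C)(C)C
F7 | step 10 | acrylate acetal | C=C[C@](C)(C[C@@H](OC(=O)/C(C)=C\C)/C=C(/C(=O)OC)C[Si](C)(C)C)[C@@H](C(OC)OC)C(=C)C(=O)OC(C)(C)C
F8 | step 5 | racemic diol | OC/C=C(\C)CC(O)/C=C(/C(=O)OC)C[Si](C)(C)C
F9 | step 5 | racemic mono-ester | C=C(CC(=O)OC/C=C(\C)CC(O)/C=C(/C(=O)OC)C[Si](C)(C)C)C(=O)OC(C)(C)C
F10 | step 5 | C8 enone | C=C(CC(=O)OC/C=C(\C)CC(=O)/C=C(/C(=O)OC)C[Si](C)(C)C)C(=O)OC(C)(C)C
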